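(The numbers in the tables were computed for an exercise.)

Late in Sunday's run starting material reads 0.6% at 30.0 min, yet target keeps falling, from 44.5% at 20.0 min to 40.1% at 60.0 min. What that decline is worth at 80 min in the new flask is the dispute.

all flasks: gas phase 48 mM (held)

|  | starting material | remark | time |
|---|---|---|---|
| Sunday's | 1.3 M | run made earlier |  |
| Tuesday's | 2.1 M | run made earlier |  |
| flask | 0.96 M |  | 80 min |

- Sunday's (time / min: target / %, starting material / %): 5.00: 24.7, 39.5; 10.0: 39.3, 12.6; 20.0: 44.5, 1.9; 30.0: 42.6, 0.6; 60.0: 40.1, 1.6
- Tuesday's (time / min: target / %, starting material / %): 12.0: 34.8, 9.7; 25.0: 39.3, 1.0; 40.0: 37.2, 1.1; 50.0: 36.7, 1.4; 60.0: 35.8, 1.1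

(each reading ± 0.5 percentage points)

- the numbers in the tables scatter with a standard deviation of 0.5 percentage points
- at the start none of the gas phase is in solution

- south-west: doubling the saturation concentration of gas phase, all else as stated
- south: doubling the transfer coefficient of the gas phase, all else as stated

- target at 80 min, in percent of the starting material charged
- the change that raises the amount of target at 80 min, in percent of the starting material charged most ("none" if none brings more than 2 percentage points) (south-west / south / none)
- amount of target at 80 min, in percent of the starting material charged, after south

The first chemist calls target an end product, so the flask keeps its peak. The highest readings of the two runs are 44.5% at 1.3 M and 39.3% at 2.1 M, and a straight line through them gives 46.7% at 0.96 M.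

The second chemist, whose side I take, reads a slow pseudo-first-order loss. Call it the fade constant, the logarithmic fall of target per minute after its highest reading. Sunday's run gives 0.00260 /min and Tuesday's 0.00267 /min, so the mean is 0.00263 /min. Faded from 20.0 min to 80 min, the same peak leaves 39.9%.

The forecast sides with the fade but says 42%, above my figure. It gives 48% after south and picks south-west: “Doubling saturation both supplies more gas and improves trapping”.

The flask gives 40.7%, and 46.0% after south. South gains 5.4 percentage points and south-west 17 points, so south-west wins. The end-product view belongs to early readings: with all amounts held, the answer differs by 5 points from the one at 80 min if the flask is read at 36.0 min on the early side or at 130 min on the late side.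

    starting material + dissolved gas ⇌ target (K = 580 /M, k = 0.0740 /M/s)
    gas phase ⇌ dissolved gas, rate k2*(csat - [dissolved gas]) (kL = 0.0410 /s)
    starting material → side product (k = 0.00180 /s)
    dissolved gas → decomposed reagent (k = 0.00300 /s)

At 80.0 min in this flask, starting material goes to side product at 0.54 of the forward rate at which it goes with dissolved gas to target. Between 40.0 min and 80.0 min target goes from 45.2% to 40.7% while side product goes from 53.7% to 58.3%. Carried to 800 min, the fade constant gives 6.13%, and the flask holds 6.05%. Taken back to the neighbour read at 20 min, it gives 47.7%; the computed target there is 47.3%.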